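## Retrosynthetic overview

1. The quinone comes last, by oxidative demethylation of a tetramethoxyarene. No ring is formed in the route: the single ring is bought as 2,3,4,5-tetramethoxytoluene and only oxidised at the end.
2. The terminal isopropylidene unit is attached by an sp3–sp2 coupling of a primary iodide with an isobutenyl-metal reagent.
3. The only stereocenter (C35, S) is set by an organocatalytic asymmetric transfer hydrogenation of a β,β-disubstituted enal that is released in the flask from a dienyl methyl ether (new variant).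
4. That dienyl ether comes from a one-carbon Wittig homologation of the ω-enal made by terminal allylic oxidation of the solanesyl chain. The chain thus supplies isoprene units 1 to 9, and the geometry of the ninth alkene is irrelevant because it is reduced.
5. The aryl–chain bond comes from an arylcopper reagent and solanesyl bromide (from solanesol).

Assumption: the phosphate salt is taken to induce the same facial sense as in its known reduction of citral, so the antipode of the salt that gives (R)-citronellal is used, and "single enantiomer" is read as the purity this catalysis delivers (about 95:5 expected).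

Abbreviations: Ar = 2,3,4,5-tetramethoxy-6-methylphenyl; (S)-TRIP = (S)-3,3′-bis(2,4,6-triisopropylphenyl)-1,1′-binaphthyl-2,2′-diyl hydrogen phosphate; Hantzsch ester = diethyl 2,6-dimethyl-1,4-dihydropyridine-3,5-dicarboxylate.

## Route

Step 1
Reactants: 1 solanesol (all-E nonaprenol)
Product: 2 solanesyl bromide
Conditions: PBr3 (0.4 equiv), pyridine (cat.), Et2O, −10 → 0 °C
Reagents that add atoms: phosphorus tribromide, BrP(Br)Br
Why: Alcohol-to-bromide substitution through a phosphite ester (SN2 at the primary allylic carbon) at low temperature keeps the 2E geometry and avoids allylic transposition.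

Step 2
Reactants: 3 2,3,4,5-tetramethoxytoluene; 2 solanesyl bromide
Product: 6 1,2,3,4-tetramethoxy-5-methyl-6-(all-E-solanesyl)benzene, via aryllithium 4 (not isolated), via arylcopper 5 (not isolated)
Conditions: n-BuLi, TMEDA, THF/hexane, 0 °C; CuBr·SMe2, −40 °C; then 2, −40 → 0 °C
Reagents that add atoms: none
Why: Directed ortho-lithiation at the only ring C–H, lithium-to-copper transmetalation and SN2 allylic substitution of the primary bromide by the soft arylcopper join ring and chain with retention of the 2E alkene; no stereocenter is formed.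

Step 3
Reactants: 6 1,2,3,4-tetramethoxy-5-methyl-6-(all-E-solanesyl)benzene
Product: 8 ω-enal Ar-CH2-(all-E C36 chain)-C(CH3)=CH… ending in (E)-CH=C(CH3)-CHO, via allylic alcohol 7 (not isolated)
Conditions: SeO2 (0.5 equiv), t-BuOOH (3 equiv), salicylic acid (10 mol%), CH2Cl2, 0 °C → rt, to about 50% conversion (6 recycled); then MnO2, CH2Cl2, rt
Reagents that add atoms: selenium dioxide, O=[Se]=O; tert-butyl hydroperoxide, CC(C)(C)OO
Why: Sharpless SeO2/t-BuOOH allylic oxidation (ene reaction, then [2,3]-sigmatropic shift) is fastest at the unhindered terminal gem-dimethyl alkene and attacks its (E)-methyl group, and MnO2 allylic oxidation then converts the alcohol to the enal; no stereocenter is formed.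

Step 4
Reactants: 8 ω-enal
Product: 9 dienyl methyl ether (terminus (E)-CH=C(CH3)-CH=CH-OCH3, 36E/36Z mixture)
Conditions: Ph3P(CH2OMe)Cl, t-BuOK, THF, 0 °C; then 8, 0 °C → rt; base-washed silica
Reagents that add atoms: (methoxymethyl)triphenylphosphonium chloride, COC[P+](c1ccccc1)(c1ccccc1)c1ccccc1.[Cl-]
Why: Wittig olefination with the non-stabilised methoxymethylene ylide turns the enal into a 1-methoxy-1,3-diene, a one-carbon-homologated masked enal whose double-bond geometry does not matter.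

Step 5
Reactants: 9 dienyl methyl ether
Product: 12 (3S)-alcohol Ar-CH2-(eight E units)-CH2CH2-CH(CH3)-CH2-CH2OH, via conjugated enal 10 (not isolated), via saturated S-aldehyde 11 (not isolated)
Conditions: morpholine (20 mol%), (S)-TRIP (25 mol%), H2O (3 equiv), 1,4-dioxane, 50 °C, 2 h; then Hantzsch ester (1.3 equiv), 50 °C, 24–48 h; then NaBH4, MeOH, 0 °C
Reagents that add atoms: water, O
Why: Proposed new method: an asymmetric counteranion-directed iminium transfer hydrogenation started from a dienyl ether instead of an enal, in which the small excess of free phosphoric acid protonates the 1-methoxy-1,3-diene at its δ-carbon, morpholine captures the conjugated oxocarbenium ion with loss of methanol to give the β,β-disubstituted iminium ion, E/Z and any β,γ isomers equilibrate through the dienamine, and the Hantzsch ester delivers hydride to C3 of the iminium ion held in the chiral (S)-TRIP phosphate ion pair to set the 3S methyl stereocenter before NaBH4 reduces the aldehyde; the closest known reaction type is the E/Z-convergent counteranion-directed transfer hydrogenation of β,β-dialkyl enals such as citral and farnesal.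

Step 6
Reactants: 12 (3S)-alcohol
Product: 13 (35S)-iodide (terminus -CH(CH3)-CH2-CH2-I)
Conditions: I2, PPh3, imidazole, CH2Cl2, 0 °C → rt
Reagents that add atoms: iodine, II
Why: Appel-type iodination (alkoxyphosphonium ion, SN2 by iodide) of the primary alcohol runs under neutral conditions that leave the polyene and the stereocenter two carbons away untouched.

Step 7
Reactants: 13 (35S)-iodide
Product: 14 1,2,3,4-tetramethoxy-5-methyl-6-[(35S)-34,35-dihydrodecaprenyl]benzene
Conditions: Me2C=CHMgBr (3 equiv), CuI (10 mol%), THF, −30 → 0 °C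
Reagents that add atoms: 2-methylprop-1-enylmagnesium bromide, CC(C)=C[Mg]Br
Why: Copper-catalysed Kochi-type sp3–sp2 cross-coupling of a primary alkyl iodide with an alkenyl Grignard reagent builds the terminal isopropylidene unit without touching the stereocenter.

Step 8
Reactants: 14 1,2,3,4-tetramethoxy-5-methyl-6-[(35S)-34,35-dihydrodecaprenyl]benzene
Product: 15 target quinone CNP0144872.1
Conditions: (NH4)2Ce(NO3)6 (2.5 equiv), MeCN/CH2Cl2/H2O, 0 °C, 20 min
Reagents that add atoms: water, O
Why: Oxidative demethylation of the para-dimethoxy arene (electron transfer to cerium, attack of water, loss of methanol) gives the 2,3-dimethoxy-para-quinone, the electron-rich ring being oxidised much faster than the isolated trisubstituted alkenes at 0 °C.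

## Compound list

1 | solanesol, (2E,6E,10E,14E,18E,22E,26E,30E)-3,7,11,15,19,23,27,31,35-nonamethylhexatriaconta-2,6,10,14,18,22,26,30,34-nonaen-1-ol | `OC/C=C(\C)CC/C=C(\C)CC/C=C(\C)CC/C=C(\C)CC/C=C(\C)CC/C=C(\C)CC/C=C(\C)CC/C=C(\C)CCC=C(C)C` | starting material

2 | solanesyl bromide, (2E,6E,10E,14E,18E,22E,26E,30E)-1-bromo-3,7,11,15,19,23,27,31,35-nonamethylhexatriaconta-2,6,10,14,18,22,26,30,34-nonaene | `BrC/C=C(\C)CC/C=C(\C)CC/C=C(\C)CC/C=C(\C)CC/C=C(\C)CC/C=C(\C)CC/C=C(\C)CC/C=C(\C)CCC=C(C)C` | intermediate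

3 | 2,3,4,5-tetramethoxytoluene | `COc1cc(C)c(OC)c(OC)c1OC` | starting material

4 | (2,3,4,5-tetramethoxy-6-methylphenyl)lithium | `[Li]c1c(C)c(OC)c(OC)c(OC)c1OC` | intermediate (not isolated)

5 | (2,3,4,5-tetramethoxy-6-methylphenyl)copper | `[Cu]c1c(C)c(OC)c(OC)c(OC)c1OC` | intermediate (not isolated)

6 | 1,2,3,4-tetramethoxy-5-methyl-6-[(2E,6E,10E,14E,18E,22E,26E,30E)-3,7,11,15,19,23,27,31,35-nonamethylhexatriaconta-2,6,10,14,18,22,26,30,34-nonaen-1-yl]benzene | `COc1c(OC)c(OC)c(C/C=C(\C)CC/C=C(\C)CC/C=C(\C)CC/C=C(\C)CC/C=C(\C)CC/C=C(\C)CC/C=C(\C)CC/C=C(\C)CCC=C(C)C)c(C)c1OC` | intermediate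

7 | (2E,6E,10E,14E,18E,22E,26E,30E,34E)-2,6,10,14,18,22,26,30,34-nonamethyl-36-(2,3,4,5-tetramethoxy-6-methylphenyl)hexatriaconta-2,6,10,14,18,22,26,30,34-nonaen-1-ol | `COc1c(OC)c(OC)c(C/C=C(\C)CC/C=C(\C)CC/C=C(\C)CC/C=C(\C)CC/C=C(\C)CC/C=C(\C)CC/C=C(\C)CC/C=C(\C)CC/C=C(\C)CO)c(C)c1OC` | intermediate (not isolated)

8 | (2E,6E,10E,14E,18E,22E,26E,30E,34E)-2,6,10,14,18,22,26,30,34-nonamethyl-36-(2,3,4,5-tetramethoxy-6-methylphenyl)hexatriaconta-2,6,10,14,18,22,26,30,34-nonaenal | `COc1c(OC)c(OC)c(C/C=C(\C)CC/C=C(\C)CC/C=C(\C)CC/C=C(\C)CC/C=C(\C)CC/C=C(\C)CC/C=C(\C)CC/C=C(\C)CC/C=C(\C)C=O)c(C)c1OC` | intermediate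

9 | 1,2,3,4-tetramethoxy-5-[(2E,6E,10E,14E,18E,22E,26E,30E,34E)-37-methoxy-3,7,11,15,19,23,27,31,35-nonamethylheptatriaconta-2,6,10,14,18,22,26,30,34,36-decaen-1-yl]-6-methylbenzene (36E/36Z mixture) | `COc1c(OC)c(OC)c(C/C=C(\C)CC/C=C(\C)CC/C=C(\C)CC/C=C(\C)CC/C=C(\C)CC/C=C(\C)CC/C=C(\C)CC/C=C(\C)CC/C=C(\C)C=COC)c(C)c1OC` | intermediate

10 | (7E,11E,15E,19E,23E,27E,31E,35E)-3,7,11,15,19,23,27,31,35-nonamethyl-37-(2,3,4,5-tetramethoxy-6-methylphenyl)heptatriaconta-2,7,11,15,19,23,27,31,35-nonaenal (2E/2Z mixture) | `COc1c(OC)c(OC)c(C/C=C(\C)CC/C=C(\C)CC/C=C(\C)CC/C=C(\C)CC/C=C(\C)CC/C=C(\C)CC/C=C(\C)CC/C=C(\C)CCCC(C)=CC=O)c(C)c1OC` | intermediate (not isolated)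

11 | (3S,7E,11E,15E,19E,23E,27E,31E,35E)-3,7,11,15,19,23,27,31,35-nonamethyl-37-(2,3,4,5-tetramethoxy-6-methylphenyl)heptatriaconta-7,11,15,19,23,27,31,35-octaenal | `COc1c(OC)c(OC)c(C/C=C(\C)CC/C=C(\C)CC/C=C(\C)CC/C=C(\C)CC/C=C(\C)CC/C=C(\C)CC/C=C(\C)CC/C=C(\C)CCC[C@H](C)CC=O)c(C)c1OC` | intermediate (not isolated)

12 | (3S,7E,11E,15E,19E,23E,27E,31E,35E)-3,7,11,15,19,23,27,31,35-nonamethyl-37-(2,3,4,5-tetramethoxy-6-methylphenyl)heptatriaconta-7,11,15,19,23,27,31,35-octaen-1-ol | `COc1c(OC)c(OC)c(C/C=C(\C)CC/C=C(\C)CC/C=C(\C)CC/C=C(\C)CC/C=C(\C)CC/C=C(\C)CC/C=C(\C)CC/C=C(\C)CCC[C@H](C)CCO)c(C)c1OC` | intermediate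

13 | 1-[(2E,6E,10E,14E,18E,22E,26E,30E,35S)-37-iodo-3,7,11,15,19,23,27,31,35-nonamethylheptatriaconta-2,6,10,14,18,22,26,30-octaen-1-yl]-2,3,4,5-tetramethoxy-6-methylbenzene | `COc1c(OC)c(OC)c(C/C=C(\C)CC/C=C(\C)CC/C=C(\C)CC/C=C(\C)CC/C=C(\C)CC/C=C(\C)CC/C=C(\C)CC/C=C(\C)CCC[C@H](C)CCI)c(C)c1OC` | intermediate

14 | 1,2,3,4-tetramethoxy-5-methyl-6-[(2E,6E,10E,14E,18E,22E,26E,30E,35S)-3,7,11,15,19,23,27,31,35,39-decamethyltetraconta-2,6,10,14,18,22,26,30,38-nonaen-1-yl]benzene | `COc1c(OC)c(OC)c(C/C=C(\C)CC/C=C(\C)CC/C=C(\C)CC/C=C(\C)CC/C=C(\C)CC/C=C(\C)CC/C=C(\C)CC/C=C(\C)CCC[C@H](C)CCC=C(C)C)c(C)c1OC` | intermediate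

15 | 2,3-dimethoxy-5-methyl-6-[(2E,6E,10E,14E,18E,22E,26E,30E,35S)-3,7,11,15,19,23,27,31,35,39-decamethyltetraconta-2,6,10,14,18,22,26,30,38-nonaen-1-yl]cyclohexa-2,5-diene-1,4-dione | `COC1=C(OC)C(=O)C(C/C=C(\C)CC/C=C(\C)CC/C=C(\C)CC/C=C(\C)CC/C=C(\C)CC/C=C(\C)CC/C=C(\C)CC/C=C(\C)CCC[C@H](C)CCC=C(C)C)=C(C)C1=O` | target

## Summary

Total step count: 8. Longest linear sequence: 8 steps (solanesol 1 to target 15); 2,3,4,5-tetramethoxytoluene 3 is used as bought and enters at step 2.

Three steps most likely to fail: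

**Step 3 (terminal selectivity of the allylic oxidation on a chain with nine trisubstituted alkenes).** The fallback sets out from 6 and comes back at 7, which is then oxidised with MnO2 to 8 as in step 3. The terminal alkene is singled out by the polar-medium bromohydrin method instead of by the intrinsic preference of SeO2. NBS in THF/water at 0 °C gives the terminal bromohydrin F1. K2CO3 in MeOH closes it to the terminal epoxide F2. Al(Oi-Pr)3 in refluxing toluene isomerises the epoxide to the isopropenyl carbinol F3. Catalytic Ph3SiOReO3 in Et2O at 0 °C then moves the hydroxyl by 1,3-transposition to the primary allylic alcohol 7. Here 7 forms as an E/Z mixture, which is of no consequence because this alkene is reduced in step 5.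

**Step 5 (the proposed new step; the unmasking, isomer funnelling and ion-pair-controlled hydride transfer must all work in one flask).** The fallback sets out from 9 and comes back at 12 with known chemistry. The events are uncoupled, and chirality is delivered by a covalently bound chiral amine instead of a chiral counter-anion. Compound 9 is hydrolysed and equilibrated (PPTS, acetone/water, rt) to the conjugated enal 10, which is isolated. Enal 10 is reduced by the known E/Z-convergent imidazolidinone iminium transfer hydrogenation to the S aldehyde 11, which is isolated. The conditions are 2-tert-butyl-3-methylimidazolidin-4-one trichloroacetate (the enantiomer that gives the S product, 20 mol%), Hantzsch ester, CHCl3, −30 °C. NaBH4 in MeOH then gives 12. This fallback makes no compound outside the list (none, F0).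

**Step 7 (sp3–sp2 coupling; reduction or elimination of the iodide may compete).** The fallback sets out from 13 and comes back at 14 with reversed polarity. Zinc dust with LiCl in THF at 40 °C inserts into the C–I bond to give the alkylzinc iodide F4. A Negishi coupling of F4 with 1-bromo-2-methylprop-1-ene under Pd(PPh3)4 (THF, 50 °C) forms the same bond.

## Further compounds

F1 | step 3 | terminal bromohydrin, 34-bromo-3,7,11,15,19,23,27,31,35-nonamethyl-1-(2,3,4,5-tetramethoxy-6-methylphenyl)hexatriaconta-2,6,10,14,18,22,26,30-octaen-35-ol (all-E, racemic at C34) | `COc1c(OC)c(OC)c(C/C=C(\C)CC/C=C(\C)CC/C=C(\C)CC/C=C(\C)CC/C=C(\C)CC/C=C(\C)CC/C=C(\C)CC/C=C(\C)CCC(Br)C(C)(C)O)c(C)c1OC`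
F2 | step 3 | terminal epoxide, 34,35-epoxide of compound 6 (all-E, racemic) | `COc1c(OC)c(OC)c(C/C=C(\C)CC/C=C(\C)CC/C=C(\C)CC/C=C(\C)CC/C=C(\C)CC/C=C(\C)CC/C=C(\C)CC/C=C(\C)CCC2OC2(C)C)c(C)c1OC`
F3 | step 3 | isopropenyl carbinol, 3,7,11,15,19,23,27,31,35-nonamethyl-1-(2,3,4,5-tetramethoxy-6-methylphenyl)hexatriaconta-2,6,10,14,18,22,26,30,35-nonaen-34-ol (all-E, racemic) | `COc1c(OC)c(OC)c(C/C=C(\C)CC/C=C(\C)CC/C=C(\C)CC/C=C(\C)CC/C=C(\C)CC/C=C(\C)CC/C=C(\C)CC/C=C(\C)CCC(O)C(C)=C)c(C)c1OC`
F0 | step 5 | none | none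
F4 | step 7 | alkylzinc iodide, [(3S,7E,11E,15E,19E,23E,27E,31E,35E)-3,7,11,15,19,23,27,31,35-nonamethyl-37-(2,3,4,5-tetramethoxy-6-methylphenyl)heptatriaconta-7,11,15,19,23,27,31,35-octaen-1-yl]zinc iodide | `COc1c(OC)c(OC)c(C/C=C(\C)CC/C=C(\C)CC/C=C(\C)CC/C=C(\C)CC/C=C(\C)CC/C=C(\C)CC/C=C(\C)CC/C=C(\C)CCC[C@H](C)CC[Zn]I)c(C)c1OC`
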